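The 14-membered carbocycle is cut at the bond between its only stereocentre, C1, and C14 (ring atoms C1–C14 numbered through the Z alkene C3=C4; C15=C16H2 is the exocyclic methylene). The feature exploited is the allylic C1–H beside C15=C16, an SN2' retron, together with the homoallylic C14–C13–C12=C11 unit, the hydroboration product of a terminal diene. In one operation a chiral copper catalyst moves the C14 alkyl group from boron to C1 of a (Z)-allylic chloride, which closes the ring, sets (R)-C1 and releases the methylene. The precursor is an achiral, acyclic hexaene methyl ester with a C16 allylic chloride and a C13=C14 diene terminus.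

Key step: step 15

Assumption: the sense of asymmetric induction in step 15 is taken by analogy with the intermolecular coupling and is not derived here; DTBM-SEGPHOS is to be used as whichever enantiomer a model coupling shows to be the one that attacks the Re face of C1.

Step 1
Reactants: 1 neryl acetate
Product: 2 6,7-epoxyneryl acetate (racemic)
Conditions: mCPBA (1.05 equiv), NaHCO3, CH2Cl2, −10 to 0 °C
Reagents that add atoms: mCPBA, O=C(OO)c1cccc(Cl)c1
Why: Prilezhaev epoxidation is fastest at the most electron-rich alkene, and the remote gem-dimethyl alkene is more nucleophilic than the 2,3-alkene, which is deactivated by its allylic acetoxy group; the racemic epoxide carbons are cleaved in step 2.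

Step 2
Reactants: 2 6,7-epoxyneryl acetate
Product: 3 (Z)-6-acetoxy-4-methylhex-4-enal (C2 to C7)
Conditions: H5IO6, THF/Et2O, 0 °C to rt
Reagents that add atoms: none
Why: Periodic acid hydrates the epoxide in the flask and cleaves the resulting 1,2-diol (Malaprade-type glycol cleavage) to acetone and the aldehyde, whose oxygen is the former epoxide oxygen, while the acetate and the Z alkene survive the mild acid.

Step 3
Reactants: 4 5-bromo-2-methylpent-2-ene; 5 trimethyl phosphonoacetate
Product: 6 methyl 2-(dimethoxyphosphoryl)-6-methylhept-5-enoate (racemic)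
Conditions: 5 (1.5 equiv), NaH, THF/DMSO, 0 °C; then 4, NaI (cat.), 50 °C
Reagents that add atoms: none
Why: SN2 C-alkylation of the sodium salt of a phosphonoacetate with a primary bromide is standard, an excess of 5 should limit dialkylation, and the new α-carbon loses its stereogenicity in step 4.

Step 4
Reactants: 3 (Z)-6-acetoxy-4-methylhex-4-enal; 6 methyl 2-(dimethoxyphosphoryl)-6-methylhept-5-enoate
Product: 7 methyl (2E,6Z)-8-acetoxy-6-methyl-2-(4-methylpent-3-en-1-yl)octa-2,6-dienoate (C2 to C12)
Conditions: LiCl, DBU, MeCN, 0 °C to rt; minor (2Z) isomer removed by chromatography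
Reagents that add atoms: none
Why: Horner–Wadsworth–Emmons olefination under lithium-mediated, reversible-addition conditions should favour the thermodynamically preferred (E)-enoate at C7=C8 (chain trans to the ester), and the mild amine base spares the acetate and the enolisable aldehyde.

Step 5
Reactants: 7 triene ester
Product: 8 methyl (2E,6Z)-8-acetoxy-2-[(E)-5-hydroxy-4-methylpent-3-en-1-yl]-6-methylocta-2,6-dienoate
Conditions: SeO2 (cat.), t-BuOOH, salicylic acid (cat.), CH2Cl2, rt
Reagents that add atoms: selenium dioxide, O=[Se]=O (oxygen carrier); tert-butyl hydroperoxide, CC(C)(C)OO (terminal oxygen source)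
Why: Selenium dioxide allylic oxidation (ene reaction, then 2,3-sigmatropic shift) attacks the most electron-rich trisubstituted alkene at its (E)-methyl group, and only the C11=C12 gem-dimethyl alkene qualifies because the other two alkenes carry an allylic acetate or an ester; any enal formed by further oxidation is the product of step 6 anyway.

Step 6
Reactants: 8 (E)-allylic alcohol
Product: 9 methyl (2E,6Z)-8-acetoxy-6-methyl-2-[(E)-4-methyl-5-oxopent-3-en-1-yl]octa-2,6-dienoate
Conditions: MnO2, CH2Cl2, rt
Reagents that add atoms: none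
Why: MnO2 oxidises allylic alcohols selectively to enals and leaves isolated alkenes, both esters and the E geometry of C11=C12 untouched.

Step 7
Reactants: 9 (E)-enal; 10 methyltriphenylphosphonium bromide
Product: 12 methyl (2E,6Z)-8-acetoxy-6-methyl-2-[(E)-4-methylhexa-3,5-dien-1-yl]octa-2,6-dienoate (C2 to C14), via methylenetriphenylphosphorane 11 (not isolated)
Conditions: 10, KN(SiMe3)2, THF, 0 °C; then 9, −78 to 0 °C
Reagents that add atoms: none
Why: Wittig methylenation of the aldehyde by the non-stabilised ylide is far faster than attack on the methyl ester or the acetate at low temperature, and 1,2-addition to the enal adds C14 without touching the E C11=C12 geometry.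

Step 8
Reactants: 12 terminal (E)-diene acetate
Product: 13 methyl (2E,6Z)-8-hydroxy-6-methyl-2-[(E)-4-methylhexa-3,5-dien-1-yl]octa-2,6-dienoate
Conditions: K2CO3 (cat.), MeOH, 0 °C
Reagents that add atoms: none
Why: Base-catalysed transesterification removes the primary allylic acetate, while the methyl enoate can only exchange methoxide for methoxide in methanol.

Step 9
Reactants: 13 neryl-type allylic alcohol
Product: 14 methyl (2E,6Z)-8-chloro-6-methyl-2-[(E)-4-methylhexa-3,5-dien-1-yl]octa-2,6-dienoate
Conditions: NCS, Me2S, CH2Cl2, −20 to 0 °C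
Reagents that add atoms: N-chlorosuccinimide, O=C1CCC(=O)N1Cl
Why: Corey–Kim chlorination displaces the alkoxysulfonium group by chloride at the primary carbon (SN2) under nearly neutral conditions, which keeps the Z geometry and avoids allylic transposition.

Step 10
Reactants: 15 propargyl alcohol; 4 5-bromo-2-methylpent-2-ene
Product: 18 (Z)-2-(iodomethylidene)-6-methylhept-5-en-1-ol, via homoprenylmagnesium bromide 16 (not isolated), via cyclic alkenylmagnesium alkoxide 17 (not isolated)
Conditions: 4 (2.5 equiv), Mg, THF, rt; then 15, CuI (10 mol%), THF, −10 °C to rt; then I2, −40 °C to rt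
Reagents that add atoms: iodine, II
Why: Copper-catalysed carbomagnesiation of propargyl alcohol is an anti addition through a five-membered magnesium alkoxide chelate, which puts the homoprenyl group on the internal carbon and magnesium cis to the CH2O group, so that iodinolysis with retention should give only the (Z)-iodoalkene.

Step 11
Reactants: 18 (Z)-iodo allylic alcohol
Product: 19 (Z)-tert-butyl{[2-(iodomethylidene)-6-methylhept-5-en-1-yl]oxy}dimethylsilane (C1, C15, C16 and side chain)
Conditions: TBSCl, imidazole, CH2Cl2, 0 °C to rt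
Reagents that add atoms: tert-butyldimethylsilyl chloride, CC(C)(C)[Si](C)(C)Cl
Why: Standard silylation of a primary alcohol with a silyl chloride and imidazole masks the hydroxyl group before the halogen–metal exchange.

Step 12
Reactants: 19 (Z)-iodoalkene silyl ether; 14 neryl-type allylic chloride
Product: 22 methyl (2E,6Z,9Z)-10-{[tert-butyl(dimethyl)silyl]oxymethyl}-6,14-dimethyl-2-[(E)-4-methylhexa-3,5-dien-1-yl]pentadeca-2,6,9,13-tetraenoate, via alkenyllithium 20 (not isolated), via alkenylzinc bromide 21 (not isolated)
Conditions: 19, t-BuLi (2 equiv), Et2O, −78 °C; ZnBr2, THF, −78 to 0 °C; then 14, Pd(PPh3)4 (5 mol%), THF, 0 °C to rt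
Reagents that add atoms: none
Why: Iodine–lithium exchange and transmetalation to zinc retain the alkene geometry, and the palladium-catalysed alkenyl–allyl Negishi coupling joins C1 to the primary allylic carbon C2 with retention of both Z geometries, the organozinc tolerating the methyl ester; exchange in Et2O at −78 °C with immediate zinc transmetalation suppresses 1,4 oxygen-to-carbon silyl migration.

Step 13
Reactants: 22 acyclic silyl ether
Product: 23 methyl (2E,6Z,9Z)-10-(hydroxymethyl)-6,14-dimethyl-2-[(E)-4-methylhexa-3,5-dien-1-yl]pentadeca-2,6,9,13-tetraenoate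
Conditions: Bu4NF, THF, 0 °C
Reagents that add atoms: none
Why: Fluoride cleaves the silicon–oxygen bond selectively and leaves the methyl ester, the skipped diene and the conjugated diene untouched.

Step 14
Reactants: 23 acyclic allylic alcohol
Product: 24 methyl (2E,6Z,9Z)-10-(chloromethyl)-6,14-dimethyl-2-[(E)-4-methylhexa-3,5-dien-1-yl]pentadeca-2,6,9,13-tetraenoate
Conditions: NCS, Me2S, CH2Cl2, −20 to 0 °C
Reagents that add atoms: N-chlorosuccinimide, O=C1CCC(=O)N1Cl
Why: Corey–Kim chlorination again converts the primary allylic alcohol into the chloride at C16 by SN2 displacement without transposition, which preserves the (Z) geometry of C1=C15 needed in step 15.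

Step 15
Reactants: 24 acyclic (Z)-allylic chloride with terminal diene
Product: 27 methyl (1E,5Z,8R,11E)-5,11-dimethyl-8-(6-methylhepta-1,5-dien-2-yl)cyclotetradeca-1,5,11-triene-1-carboxylate, via B-alkyl-9-BBN 25 (not isolated), via potassium methoxyborate 26 (not isolated)
Conditions: 9-BBN dimer (0.53 equiv), THF, 0 °C to rt; then this solution by syringe pump into (CuOTf)2·C6H5CH3 (20 mol% Cu), DTBM-SEGPHOS (22 mol%, the enantiomer that delivers the (8R) product), KOMe (1.2 equiv), 1,4-dioxane/THF, 25 °C, final concentration 2 mM
Reagents that add atoms: none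
Why: Proposed new method: 9-BBN should add only to the monosubstituted C13=C14 end of the diene and place boron on C14, methoxide turns the borane into a borate that passes this primary alkyl group to the bisphosphine-bound monovalent copper centre, and the alkylcopper then adds to C1=C15 anti to the C16–Cl bond and expels chloride (addition–elimination, or reductive elimination from a γ-σ-allyl trivalent copper species), so that the C14–C1 bond and the C15=C16H2 group arise together. The closest known reaction types are the intermolecular copper-catalysed enantioselective γ-selective coupling of alkyl-9-BBN reagents with (Z)-allylic chlorides and the copper-catalysed asymmetric SN2' substitution of β-substituted allylic chlorides, whereas an intramolecular, macrocyclic case on a β-alkyl allylic chloride has not been shown. The 14-membered carbocycle closes in the 14-exo mode, because the attacked C1=C15 bond ends up outside the ring as the methylene. The C1 stereocentre is controlled by the chiral bisphosphine on copper, which has to deliver C14 to the Re face of C1 (C15 > C2 > H) of the geometrically pure (Z)-alkene to give (R). The step needs γ attack (C1, 14-ring) over α attack (C16, 16-ring), one alkene face and cyclisation over oligomerisation, which are addressed by the SN2' preference of ligated alkylcopper, by the single (Z) geometry of the chloride and by slow addition at high dilution. The substrate is suited because it holds no 1,1-disubstituted alkene before this step, its α-branched enoate is a poor acceptor for alkylcopper, and methoxide cannot alter a methyl ester.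

Step 16
Reactants: 27 macrocyclic methyl ester
Product: 28 (1E,5Z,8R,11E)-5,11-dimethyl-8-(6-methylhepta-1,5-dien-2-yl)cyclotetradeca-1,5,11-triene-1-carboxylic acid (CNP0168903.1)
Conditions: LiOH, THF/MeOH/H2O, 45 °C; then aqueous HCl to pH 3
Reagents that add atoms: lithium hydroxide, [Li+].[OH-] (its oxygen becomes the carboxyl OH)
Why: Saponification by acyl–oxygen cleavage of the hindered α-substituted enoate needs only gentle warming, and C1, an unactivated allylic methine, cannot epimerise under these conditions.

Compound list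
1 | neryl acetate, (Z)-3,7-dimethylocta-2,6-dien-1-yl acetate | CC(C)=CCC/C(C)=C\COC(C)=O | starting material
2 | 6,7-epoxyneryl acetate, (Z)-5-(3,3-dimethyloxiran-2-yl)-3-methylpent-2-en-1-yl acetate, racemic | CC1(C)OC1CC/C(C)=C\COC(C)=O | intermediate
3 | (Z)-6-acetoxy-4-methylhex-4-enal | O=CCC/C(C)=C\COC(C)=O | intermediate
4 | 5-bromo-2-methylpent-2-ene (homoprenyl bromide) | CC(C)=CCCBr | starting material
5 | trimethyl phosphonoacetate | COC(=O)CP(=O)(OC)OC | starting material
6 | methyl 2-(dimethoxyphosphoryl)-6-methylhept-5-enoate, racemic | COC(=O)C(CCC=C(C)C)P(=O)(OC)OC | intermediate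
7 | methyl (2E,6Z)-8-acetoxy-6-methyl-2-(4-methylpent-3-en-1-yl)octa-2,6-dienoate | CC(=O)OC/C=C(/C)CC/C=C(/C(=O)OC)CCC=C(C)C | intermediate
8 | methyl (2E,6Z)-8-acetoxy-2-[(E)-5-hydroxy-4-methylpent-3-en-1-yl]-6-methylocta-2,6-dienoate | CC(=O)OC/C=C(/C)CC/C=C(/C(=O)OC)CC/C=C(\C)CO | intermediate
9 | methyl (2E,6Z)-8-acetoxy-6-methyl-2-[(E)-4-methyl-5-oxopent-3-en-1-yl]octa-2,6-dienoate | CC(=O)OC/C=C(/C)CC/C=C(/C(=O)OC)CC/C=C(\C)C=O | intermediate
10 | methyltriphenylphosphonium bromide | C[P+](c1ccccc1)(c1ccccc1)c1ccccc1.[Br-] | starting material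
11 | methylenetriphenylphosphorane | C=P(c1ccccc1)(c1ccccc1)c1ccccc1 | intermediate
12 | methyl (2E,6Z)-8-acetoxy-6-methyl-2-[(E)-4-methylhexa-3,5-dien-1-yl]octa-2,6-dienoate | CC(=O)OC/C=C(/C)CC/C=C(/C(=O)OC)CC/C=C(\C)C=C | intermediate
13 | methyl (2E,6Z)-8-hydroxy-6-methyl-2-[(E)-4-methylhexa-3,5-dien-1-yl]octa-2,6-dienoate | OC/C=C(/C)CC/C=C(/C(=O)OC)CC/C=C(\C)C=C | intermediate
14 | methyl (2E,6Z)-8-chloro-6-methyl-2-[(E)-4-methylhexa-3,5-dien-1-yl]octa-2,6-dienoate | ClC/C=C(/C)CC/C=C(/C(=O)OC)CC/C=C(\C)C=C | intermediate
15 | propargyl alcohol | C#CCO | starting material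
16 | (4-methylpent-3-en-1-yl)magnesium bromide | CC(C)=CCC[Mg]Br | intermediate
17 | 4-(4-methylpent-3-en-1-yl)-2,5-dihydro-1,2-oxamagnesole (cyclic alkenylmagnesium alkoxide) | CC(C)=CCCC1=C[Mg]OC1 | intermediate
18 | (Z)-2-(iodomethylidene)-6-methylhept-5-en-1-ol | I/C=C(\CO)CCC=C(C)C | intermediate
19 | (Z)-tert-butyl{[2-(iodomethylidene)-6-methylhept-5-en-1-yl]oxy}dimethylsilane | I/C=C(\CO[Si](C)(C)C(C)(C)C)CCC=C(C)C | intermediate
20 | (Z)-alkenyllithium from 19 (lithium in place of iodine, cis to CH2OTBS) | [Li]/C=C(\CO[Si](C)(C)C(C)(C)C)CCC=C(C)C | intermediate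
21 | (Z)-alkenylzinc bromide from 20 | Br[Zn]/C=C(\CO[Si](C)(C)C(C)(C)C)CCC=C(C)C | intermediate
22 | methyl (2E,6Z,9Z)-10-{[tert-butyl(dimethyl)silyl]oxymethyl}-6,14-dimethyl-2-[(E)-4-methylhexa-3,5-dien-1-yl]pentadeca-2,6,9,13-tetraenoate | CC(C)=CCC/C(CO[Si](C)(C)C(C)(C)C)=C/C/C=C(/C)CC/C=C(/C(=O)OC)CC/C=C(\C)C=C | intermediate
23 | methyl (2E,6Z,9Z)-10-(hydroxymethyl)-6,14-dimethyl-2-[(E)-4-methylhexa-3,5-dien-1-yl]pentadeca-2,6,9,13-tetraenoate | CC(C)=CCC/C(CO)=C/C/C=C(/C)CC/C=C(/C(=O)OC)CC/C=C(\C)C=C | intermediate
24 | methyl (2E,6Z,9Z)-10-(chloromethyl)-6,14-dimethyl-2-[(E)-4-methylhexa-3,5-dien-1-yl]pentadeca-2,6,9,13-tetraenoate | CC(C)=CCC/C(CCl)=C/C/C=C(/C)CC/C=C(/C(=O)OC)CC/C=C(\C)C=C | intermediate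
25 | methyl (2E,6Z,9Z)-2-[(E)-6-(9-borabicyclo[3.3.1]nonan-9-yl)-4-methylhex-3-en-1-yl]-10-(chloromethyl)-6,14-dimethylpentadeca-2,6,9,13-tetraenoate | CC(C)=CCC/C(CCl)=C/C/C=C(/C)CC/C=C(/C(=O)OC)CC/C=C(\C)CCB1C2CCCC1CCC2 | intermediate
26 | potassium B-methoxyborate of 25 | CC(C)=CCC/C(CCl)=C/C/C=C(/C)CC/C=C(/C(=O)OC)CC/C=C(\C)CC[B-]1(OC)C2CCCC1CCC2.[K+] | intermediate
27 | methyl (1E,5Z,8R,11E)-5,11-dimethyl-8-(6-methylhepta-1,5-dien-2-yl)cyclotetradeca-1,5,11-triene-1-carboxylate | C=C(CCC=C(C)C)[C@H]1C/C=C(/C)CC/C=C(/C(=O)OC)CC/C=C(\C)CC1 | intermediate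
28 | (1E,5Z,8R,11E)-5,11-dimethyl-8-(6-methylhepta-1,5-dien-2-yl)cyclotetradeca-1,5,11-triene-1-carboxylic acid | C=C(CCC=C(C)C)[C@H]1C/C=C(/C)CC/C=C(/C(=O)O)CC/C=C(\C)CC1 | target

Total step count: 16. Longest linear sequence: 13 steps (steps 1, 2, 4 to 9 and 12 to 16, from neryl acetate).

Steps most likely to fail

Step 15 (Proposed new method). Transfer of the C14 alkyl group from the borate to copper and its delivery to C1 may be too slow at high dilution. Oligomerisation, attack at C16 or poor facial discrimination on the β-substituted alkene could then take over. The fallback uses known reactions only, sets out from 24 and comes back at 27.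
- Hydroboration of 24 with 9-BBN as before, but with oxidative work-up (NaBO3·4H2O, THF/H2O), should give the C14 primary alcohol F1.
- Buffered Dess–Martin oxidation should give the chloro aldehyde F2, which is used at once because it is β,γ-unsaturated.
- CrCl2 in THF at high dilution then effects an intramolecular Nozaki–Hiyama–Kishi allylation, a ring closure of established type for 14-membered terpenoid carbocycles. The allylchromium formed at C16 adds through its γ-carbon C1 to the C14 aldehyde, which closes the same C1–C14 bond and creates the same C15=C16 methylene. The product is the racemic macrocyclic homoallylic alcohol F3, with a hydroxyl group on C14.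
- Preparative chromatography on a chiral stationary phase provides the C1-(R) macrocyclic alcohol F4. Either C14 epimer serves, since C14 becomes CH2.
- Barton–McCombie deoxygenation through the imidazole-1-carbothioate F5 returns to 27 (1,1'-thiocarbonyldiimidazole, DMAP, CH2Cl2; then Bu3SnH, AIBN, toluene, 80 °C). A high stannane concentration is used to outrun radical cyclisation.

Step 4. The elimination from the small dimethyl phosphonate may discriminate poorly between the two alkene geometries, leaving a large share of (2Z)-enoate that is hard to remove. The fallback sets out from 4 (used with 3) and comes back at 7. Commercial methyl (triphenylphosphoranylidene)acetate, Ph3P=CHCO2Me, is alkylated with 4 (NaI cat., EtOAc, reflux; a second equivalent of the ylide acts as base) to the α-homoprenyl stabilised ylide F6. Its thermal Wittig reaction with aldehyde 3 (toluene, 80 °C) should give 7, since α-alkyl stabilised ylides are reliably E-selective with unbranched aldehydes.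

Step 5. The selenium-mediated C–H oxidation may over-oxidise, attack other allylic methylene groups or stall. The fallback sets out from 7 and comes back at 9, bypassing 8 and step 6. Selective mCPBA epoxidation of the electron-rich C11=C12 alkene (buffered, CH2Cl2, 0 °C) gives the C11,C12-epoxide F7. H5IO6 cleavage gives the C11 aldehyde F8. A Wittig reaction with commercial 2-(triphenylphosphoranylidene)propanal, Ph3P=C(CH3)CHO (toluene, 90 °C), then builds the (E)-2-methyl enal 9 directly.

Further compounds
F1 | step 15 | methyl (2E,6Z,9Z)-10-(chloromethyl)-2-[(E)-6-hydroxy-4-methylhex-3-en-1-yl]-6,14-dimethylpentadeca-2,6,9,13-tetraenoate | CC(C)=CCC/C(CCl)=C/C/C=C(/C)CC/C=C(/C(=O)OC)CC/C=C(\C)CCO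
F2 | step 15 | methyl (2E,6Z,9Z)-10-(chloromethyl)-6,14-dimethyl-2-[(E)-4-methyl-6-oxohex-3-en-1-yl]pentadeca-2,6,9,13-tetraenoate | CC(C)=CCC/C(CCl)=C/C/C=C(/C)CC/C=C(/C(=O)OC)CC/C=C(\C)CC=O
F3 | step 15 | methyl (1E,5Z,11E)-9-hydroxy-5,11-dimethyl-8-(6-methylhepta-1,5-dien-2-yl)cyclotetradeca-1,5,11-triene-1-carboxylate, racemic | C=C(CCC=C(C)C)C1C/C=C(/C)CC/C=C(/C(=O)OC)CC/C=C(\C)CC1O
F4 | step 15 | methyl (1E,5Z,8R,11E)-9-hydroxy-5,11-dimethyl-8-(6-methylhepta-1,5-dien-2-yl)cyclotetradeca-1,5,11-triene-1-carboxylate, carbinol carbon either way | C=C(CCC=C(C)C)[C@H]1C/C=C(/C)CC/C=C(/C(=O)OC)CC/C=C(\C)CC1O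
F5 | step 15 | O-alkyl imidazole-1-carbothioate of F4 | C=C(CCC=C(C)C)[C@H]1C/C=C(/C)CC/C=C(/C(=O)OC)CC/C=C(\C)CC1OC(=S)n1ccnc1
F6 | step 4 | methyl 6-methyl-2-(triphenylphosphoranylidene)hept-5-enoate | COC(=O)C(CCC=C(C)C)=P(c1ccccc1)(c1ccccc1)c1ccccc1
F7 | step 5 | methyl (2E,6Z)-8-acetoxy-2-[2-(3,3-dimethyloxiran-2-yl)ethyl]-6-methylocta-2,6-dienoate, racemic | CC(=O)OC/C=C(/C)CC/C=C(/C(=O)OC)CCC1OC1(C)C
F8 | step 5 | methyl (2E,6Z)-8-acetoxy-6-methyl-2-(3-oxopropyl)octa-2,6-dienoate | CC(=O)OC/C=C(/C)CC/C=C(/C(=O)OC)CCC=O
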